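The route rests on disconnecting the C3'–C8'' interflavone bond. This bond sits between O4' on ring B of the 6-methyl-7-methoxyflavone (unit 1) and O7'' on ring A of the apigenin half (unit 2). A single CH2 group linking these two oxygens therefore holds C3' against C8''. The precursor is a 3'-iodo unit 1 flavone joined through O4'–CH2–O7'' to 5'',4'''-di-O-benzylapigenin, whose C8''–H carries no activating group. One palladium-catalysed direct arylation then makes the hindered biaryl bond and closes a seven-membered dibenzo-1,3-dioxepine. BCl3 finally strips the bridge, both benzyl groups and the 5-O-methyl group.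

Key step: step 8

Assumption: the target string carries no descriptor for the C3'–C8'' axis, so the axis is treated as configurationally undefined and no atroposelection is attempted.

Atom labels: in unit 1 the chromenone is unprimed and its ring B singly primed. In unit 2 the chromenone is doubly primed and its ring B triply primed.

Notes on the chemistry:
- Ring A of unit 1 carries three oxygens (O1, O5, O7), whereas 2,6-dimethoxytoluene has only two. Plain acylation of that arene would give a ketone with no ortho hydroxyl, and the pyranone could not be closed.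
- Step 1 therefore installs the missing oxygen at the symmetric ring position. This also makes the acylation and the cyclisation regiochemically unambiguous, giving the 6-methyl and never the 8-methyl isomer.
- Iodide released in a direct arylation slows the catalyst, so Ag2CO3 is part of the key-step reagent set.
- Cyclohexene in step 6 and pentamethylbenzene in step 9 keep stray electrophiles off the electron-rich rings.

Step 1
Reactants: 1 2,6-dimethoxytoluene
Product: 3 3,5-dimethoxy-4-methylphenol, via aryl pinacol boronate 2 (not isolated)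
Conditions: [Ir(OMe)(cod)]2 (cat.), 4,4'-di-tert-butyl-2,2'-bipyridine (cat.), B2pin2 (0.6 equiv), THF, 80 °C; evaporate; then KHSO5 (as 2KHSO5·KHSO4·K2SO4, 1 equiv), acetone/H2O, rt, short contact
Reagents that add atoms: bis(pinacolato)diboron, CC1(C)OB(OC1(C)C)B1OC(C)(C)C(C)(C)O1 (boryl group of 2); potassium peroxymonosulfate, [K+].[O-]S(=O)(=O)OO (phenol oxygen of 3)
Why: Iridium-catalysed C–H borylation is sterically governed and should touch only C4–H, the one ring position of 1 without an ortho substituent, and ipso-oxidation of the boronate then supplies the third ring oxygen, the future O1 (one-pot C–H borylation/oxidation to a phenol).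

Step 2
Reactants: 3 3,5-dimethoxy-4-methylphenol
Product: 4 1-(6-hydroxy-2,4-dimethoxy-3-methylphenyl)ethan-1-one
Conditions: Ac2O (1.2 equiv), BF3·OEt2 (3 equiv), 85 °C; then H2O
Reagents that add atoms: acetic anhydride, CC(=O)OC(C)=O
Why: In this Friedel–Crafts/Fries-type ortho-acylation of a phenol the para position is blocked by the methyl group and the two ortho positions are equivalent by symmetry, so a single o-hydroxyacetophenone, held as its BF2 chelate until work-up, should form.

Step 3
Reactants: 4 1-(6-hydroxy-2,4-dimethoxy-3-methylphenyl)ethan-1-one; 5 4-hydroxy-3-iodobenzaldehyde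
Product: 6 (E)-1-(6-hydroxy-2,4-dimethoxy-3-methylphenyl)-3-(4-hydroxy-3-iodophenyl)prop-2-en-1-one
Conditions: KOH (50 % aq., excess), EtOH, rt to 40 °C, prolonged; then 1 M HCl
Reagents that add atoms: none
Why: In this Claisen–Schmidt condensation the ketone enolate adds to the non-enolisable aldehyde and E1cB loss of water gives the E-enone under thermodynamic control; the phenoxide form of 5 only slows the addition, which excess base and time make up for, and the aryl iodide is inert.

Step 4
Reactants: 6 (E)-chalcone
Product: 7 2-(4-hydroxy-3-iodophenyl)-5,7-dimethoxy-6-methyl-4H-chromen-4-one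
Conditions: I2 (10 mol %), DMSO, 130 °C
Reagents that add atoms: none
Why: In this iodine-catalysed oxidative cyclisation of a 2'-hydroxychalcone, oxa-Michael closure through the only free ortho hydroxyl, α-iodination and loss of HI give the flavone while DMSO re-oxidises HI, and because the other ortho oxygen is methylated only the 6-methyl isomer can arise.

Step 5
Reactants: 7 4'-hydroxy-3'-iodo-5,7-dimethoxy-6-methylflavone; 8 chloromethyl methyl sulfide
Product: 9 3'-iodo-5,7-dimethoxy-6-methyl-4'-(methylsulfanylmethoxy)flavone
Conditions: NaH (1.2 equiv), DMF, 0 °C; then 8 (1.3 equiv), rt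
Reagents that add atoms: none
Why: Williamson O-alkylation of the only acidic hydroxyl by the very SN2-active α-chloro sulfide should give the base-stable methylthiomethyl ether.

Step 6
Reactants: 9 methylthiomethyl ether of unit 1; 10 apigenin
Product: 12 O4'–CH2–O7''-bridged bis-flavone diol, via chloromethyl ether 11 (not isolated)
Conditions: SO2Cl2 (1.05 equiv), cyclohexene (2 equiv), CH2Cl2, −78 to 0 °C; evaporate; then 10 (1.5 equiv), K2CO3 (1.5 equiv), DMF, 0 °C to rt
Reagents that add atoms: sulfuryl chloride, O=S(=O)(Cl)Cl (chlorine of 11)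
Why: Chlorinolysis of the O,S-acetal (S-chlorination and collapse to the aryloxymethyl chloride, far faster at low temperature than ring chlorination, with cyclohexene trapping MeSCl) is followed by a Williamson alkylation in which one equivalent of carbonate per apigenin ionises only the most acidic 7-OH, while the chelated 5-OH is inert and 4'-OH stays largely protonated.

Step 7
Reactants: 12 bridged bis-flavone diol
Product: 13 3'-iodo unit 1 flavone linked through O4'–CH2–O7'' to 5'',4'''-di-O-benzylapigenin
Conditions: BnBr (3 equiv), K2CO3 (4 equiv), DMF, 60 °C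
Reagents that add atoms: benzyl bromide, BrCc1ccccc1
Why: Williamson benzylation under forcing carbonate conditions should cap the 4'''-phenol and also the hydrogen-bonded 5''-OH, while the diaryl formaldehyde acetal and the aryl iodide are inert to base.

Step 8
Reactants: 13 bridged iodo bis-flavone
Product: 14 methylene-bridged protected biflavone (C3'–C8'' bond inside a dibenzo[d,f][1,3]dioxepine)
Conditions: Pd(OAc)2 (10 mol %), PCy3·HBF4 (20 mol %), PivOH (30 mol %), K2CO3 (2 equiv), Ag2CO3 (0.5 equiv), DMA (0.01 M), 110 °C, argon
Reagents that add atoms: none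
Why: Zerovalent palladium formed from Pd(OAc)2 and PCy3 adds oxidatively to the C3'–I bond, Ag2CO3 takes the iodide out as AgI (free iodide slows this catalysis) and pivalate occupies the vacant site on divalent palladium. The bound pivalate removes H8'' while the Pd–C8'' bond forms (concerted metalation–deprotonation), and reductive elimination then makes the C3'–C8'' bond and returns zerovalent palladium. The closest known reaction type is the intramolecular direct arylation of tethered aryl halides with Pd(OAc)2, a trialkylphosphine and pivalate, which is established up to seven-membered rings, and one-atom acetal tethers are an established way to 2,2'-biphenols. The one ring closed is the seven-membered dibenzo[d,f][1,3]dioxepine (C3', C4', O4', CH2, O7'', C7'', C8''), closed by contraction of an eight-membered palladacycle in the aryl–aryl reductive elimination, both bond termini lying inside the new ring. No stereocentre is created, and the bridged biaryl axis forms as a racemate, which is all that the target requires. The step needs C8'' over C6'', both ortho to O7'': the benzylic CH2 on O5'' is turned away from the C4'' carbonyl and lies beside H6'', which shields C6'' and biases the O7''–CH2 bond towards the C8'' side, whereas C8'' has only the tied-back ring oxygen O1'' as its other neighbour and should bear the more acidic hydrogen; high dilution suppresses intermolecular arylation at C8 of unit 1.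

Step 9
Reactants: 14 methylene-bridged protected biflavone
Product: 15 target, 8-[2-hydroxy-5-(5-hydroxy-7-methoxy-6-methyl-4-oxo-4H-chromen-2-yl)phenyl]-5,7-dihydroxy-2-(4-hydroxyphenyl)-4H-chromen-4-one
Conditions: BCl3 (1 M in CH2Cl2, 12 equiv), pentamethylbenzene (8 equiv), CH2Cl2, −78 °C to rt; then MeOH, 0 to 40 °C, evaporate
Reagents that add atoms: none
Why: In this Lewis-acid ether cleavage BCl3 removes the benzyl ethers in the cold (cation taken up by pentamethylbenzene in a Friedel–Crafts capture), opens the diaryl acetal to a borate and an aryl chloromethyl ether that methanolysis clears as dimethoxymethane, and on warming cleaves only the 5-O-methyl group that can form a six-membered boron chelate with the C4 carbonyl, so the unchelated 7-O-methyl group should stay.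

Compound list
1 | 2,6-dimethoxytoluene | COc1cccc(OC)c1C | starting material
2 | 2-(3,5-dimethoxy-4-methylphenyl)-4,4,5,5-tetramethyl-1,3,2-dioxaborolane | COc1cc(B2OC(C)(C)C(C)(C)O2)cc(OC)c1C | intermediate
3 | 3,5-dimethoxy-4-methylphenol | COc1cc(O)cc(OC)c1C | intermediate
4 | 1-(6-hydroxy-2,4-dimethoxy-3-methylphenyl)ethan-1-one | CC(=O)c1c(O)cc(OC)c(C)c1OC | intermediate
5 | 4-hydroxy-3-iodobenzaldehyde | O=Cc1ccc(O)c(I)c1 | starting material
6 | (E)-1-(6-hydroxy-2,4-dimethoxy-3-methylphenyl)-3-(4-hydroxy-3-iodophenyl)prop-2-en-1-one | COc1cc(O)c(C(=O)/C=C/c2ccc(O)c(I)c2)c(OC)c1C | intermediate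
7 | 2-(4-hydroxy-3-iodophenyl)-5,7-dimethoxy-6-methyl-4H-chromen-4-one | COc1cc2oc(-c3ccc(O)c(I)c3)cc(=O)c2c(OC)c1C | intermediate
8 | chloromethyl methyl sulfide | CSCCl | starting material
9 | 2-[3-iodo-4-(methylsulfanylmethoxy)phenyl]-5,7-dimethoxy-6-methyl-4H-chromen-4-one | COc1cc2oc(-c3ccc(OCSC)c(I)c3)cc(=O)c2c(OC)c1C | intermediate
10 | apigenin | O=c1cc(-c2ccc(O)cc2)oc2cc(O)cc(O)c12 | starting material
11 | 2-[4-(chloromethoxy)-3-iodophenyl]-5,7-dimethoxy-6-methyl-4H-chromen-4-one | COc1cc2oc(-c3ccc(OCCl)c(I)c3)cc(=O)c2c(OC)c1C | intermediate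
12 | 5-hydroxy-2-(4-hydroxyphenyl)-7-{[4-(5,7-dimethoxy-6-methyl-4-oxo-4H-chromen-2-yl)-2-iodophenoxy]methoxy}-4H-chromen-4-one | COc1cc2oc(-c3ccc(OCOc4cc(O)c5c(=O)cc(-c6ccc(O)cc6)oc5c4)c(I)c3)cc(=O)c2c(OC)c1C | intermediate
13 | 5-benzyloxy-2-(4-benzyloxyphenyl)-7-{[4-(5,7-dimethoxy-6-methyl-4-oxo-4H-chromen-2-yl)-2-iodophenoxy]methoxy}-4H-chromen-4-one (key-step precursor) | COc1cc2oc(-c3ccc(OCOc4cc(OCc5ccccc5)c5c(=O)cc(-c6ccc(OCc7ccccc7)cc6)oc5c4)c(I)c3)cc(=O)c2c(OC)c1C | intermediate
14 | O4',O7''-methylene-bridged 5'',4'''-di-O-benzyl-5,7-di-O-methyl-6-methyl-3',8''-biflavone (key-step product) | COc1cc2oc(-c3ccc4OCOc5cc(OCc6ccccc6)c6c(=O)cc(-c7ccc(OCc8ccccc8)cc7)oc6c5-c4c3)cc(=O)c2c(OC)c1C | intermediate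
15 | 6-methyl-7-O-methylamentoflavone (CNP0113589.0) | COc1cc2oc(-c3ccc(O)c(-c4c(O)cc(O)c5c(=O)cc(-c6ccc(O)cc6)oc45)c3)cc(=O)c2c(O)c1C | target

Total step count: 9. Longest linear sequence: 9 steps (1 to 15); 5, 8 and 10 enter as purchased materials.

Steps most likely to fail

Step 8.
- The tethered arylpalladium species may be reduced (protodeiodination) faster than it closes the seven-membered ring, or metalation may spread to C6''.
- The fallback drops the tether and uses an intermolecular Suzuki–Miyaura biaryl synthesis with both partners functionalised. It sets out from 7 and 10 and comes back at 15.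
- Benzylation of 7 (BnBr, K2CO3, DMF) should give 4'-benzyloxy-3'-iodo-5,7-dimethoxy-6-methylflavone F1. Miyaura borylation (B2pin2, PdCl2(dppf), KOAc, dioxane, 90 °C) should then give its 3'-pinacol boronate F2.
- Exhaustive benzylation of 10 should give 5,7,4'-tri-O-benzylapigenin F3. Electrophilic iodination (NIS, cat. TFA, MeCN) should give 8-iodo-5,7,4'-tri-O-benzylapigenin F4. The site of attack can be checked and any isomer removed at this monomer stage.
- Coupling of F2 with F4 (Pd(PPh3)4, K3PO4, dioxane/H2O, 90 °C) should give the unbridged protected biflavone F5. BCl3 with pentamethylbenzene, as in step 9, then leads to 15.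

Step 6.
- Alkylation may spread from O7'' to O4''' or occur twice, and the chloromethyl ether may be lost to hydrolysis while the poorly soluble triol reacts slowly.
- The fallback replaces chemoselection on the free triol by protecting-group control. It sets out from 10 and comes back at 12.
- Peracetylation (Ac2O, pyridine) should give apigenin triacetate F6.
- Thiophenol and imidazole in NMP should remove only the most electrophilic 7-acetate, giving 5,4'-di-O-acetylapigenin F7.
- The single free hydroxyl of F7 is alkylated by 11 (K2CO3, DMF, 0 °C) to the bridged diacetate F8. Methanolysis (K2CO3, MeOH, rt) returns to 12.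

Step 9.
- Several things can go wrong when four kinds of C–O bond are cut in one flask. Benzyl or aryloxymethyl cations may alkylate the phloroglucinol ring, the acetal may open incompletely, and the 7-O-methyl group may be eroded.
- The fallback unmasks each group by its own mechanism. It sets out from 14 and comes back at 15.
- Hydrogenolysis (H2, 1 atm, Pd/C, THF/MeOH) should remove both benzyl groups without any cation and give the bridged 5'',4'''-diol F9.
- Brønsted-acid transacetalisation (conc. HCl, MeOH/THF, 60 °C) should release the bridge into the solvent and give the 5-O-methyl ether of the target F10.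
- Chelation-controlled demethylation (AlCl3, MeCN, 70 °C) should then cleave only the 5-O-methyl group and give 15.

Further compounds
F1 | step 8 | 2-(4-benzyloxy-3-iodophenyl)-5,7-dimethoxy-6-methyl-4H-chromen-4-one | COc1cc2oc(-c3ccc(OCc4ccccc4)c(I)c3)cc(=O)c2c(OC)c1C
F2 | step 8 | 2-[4-benzyloxy-3-(4,4,5,5-tetramethyl-1,3,2-dioxaborolan-2-yl)phenyl]-5,7-dimethoxy-6-methyl-4H-chromen-4-one | COc1cc2oc(-c3ccc(OCc4ccccc4)c(B4OC(C)(C)C(C)(C)O4)c3)cc(=O)c2c(OC)c1C
F3 | step 8 | 5,7,4'-tri-O-benzylapigenin | O=c1cc(-c2ccc(OCc3ccccc3)cc2)oc2cc(OCc3ccccc3)cc(OCc3ccccc3)c12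
F4 | step 8 | 8-iodo-5,7,4'-tri-O-benzylapigenin | O=c1cc(-c2ccc(OCc3ccccc3)cc2)oc2c(I)c(OCc3ccccc3)cc(OCc3ccccc3)c12
F5 | step 8 | 4',5'',7'',4'''-tetra-O-benzyl-5,7-di-O-methyl-6-methyl-3',8''-biflavone | COc1cc2oc(-c3ccc(OCc4ccccc4)c(-c4c(OCc5ccccc5)cc(OCc5ccccc5)c5c(=O)cc(-c6ccc(OCc7ccccc7)cc6)oc45)c3)cc(=O)c2c(OC)c1C
F6 | step 6 | apigenin triacetate | CC(=O)Oc1ccc(cc1)-c1cc(=O)c2c(OC(C)=O)cc(OC(C)=O)cc2o1
F7 | step 6 | 5,4'-di-O-acetylapigenin | CC(=O)Oc1ccc(cc1)-c1cc(=O)c2c(OC(C)=O)cc(O)cc2o1
F8 | step 6 | O4'–CH2–O7''-bridged bis-flavone 5'',4'''-diacetate | COc1cc2oc(-c3ccc(OCOc4cc(OC(C)=O)c5c(=O)cc(-c6ccc(OC(C)=O)cc6)oc5c4)c(I)c3)cc(=O)c2c(OC)c1C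
F9 | step 9 | O4',O7''-methylene-bridged 5,7-di-O-methyl-6-methyl-3',8''-biflavone-5'',4'''-diol | COc1cc2oc(-c3ccc4OCOc5cc(O)c6c(=O)cc(-c7ccc(O)cc7)oc6c5-c4c3)cc(=O)c2c(OC)c1C
F10 | step 9 | 5,7-di-O-methyl-6-methylamentoflavone | COc1cc2oc(-c3ccc(O)c(-c4c(O)cc(O)c5c(=O)cc(-c6ccc(O)cc6)oc45)c3)cc(=O)c2c(OC)c1C
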